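**Plan**

- Retrosynthesis: the C11–C12 bond is cut first (B-alkyl Suzuki–Miyaura coupling of a C9 vinyl group with a Z β-iodo enoate). The 6-hydroxy-7-en-8-al array is traced to a 6,7-epoxy 8-aldehyde (E1cB opening). Ring A is then cut at C1–C2 and C4–C5 ([3+3] annulation), and last the C10–C1 bond (nitromethane Michael addition).
- Forward: ring B is bought as ethyl 2-methyl-4-oxocyclohex-2-ene-1-carboxylate and C10 is made quaternary. Ring A is annulated in one palladium/base cascade and the nitro group is removed. Ring B is then adjusted (C17 by radical acetal addition, a C6=C7 alkene, a C9 vinyl group), the side chain is coupled, and the last step reveals the 6-hydroxy enal.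
- Enabling feature: in ring B the quaternary C10 carries C1 as CH2NO2 and is flanked by the C5 methylene α to the C6 ketone. C1 (nitronate) and C5 (enolate) therefore form a 1,3-carbon,carbon bis-nucleophile across C10. It matches 3-methylbut-2-enal diacetate, a 1,3-bis-electrophile at its acetal carbon (C2) and its CMe2 alkene terminus (C4).
- Stereochemistry: C10 comes from the catalyst-controlled Michael addition. C5 and C9 are set by equilibration (each is α to a carbonyl) to the trans-decalin with an equatorial C9 substituent. C6 comes from epoxidation on the face away from the axial C10 and C4 methyls and is carried over by the E1cB step. The C13=C14 geometry comes from anti-hydroiodination and a stereoretentive coupling.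

Key step: step 3

Remark: locants C1–C20 in the text are labdane locants (C4 bears the geminal methyls, C10 the angular methyl C20, C17 is the carbon on C8, C11–C16 form the side chain). Compound 1 is used as the racemate because its ester-bearing centre is configurationally labile.

**Route**

Step 1
Reactants: 1 ethyl 2-methyl-4-oxocyclohex-2-ene-1-carboxylate (racemic), 2 nitromethane
Product: 3 ethyl (1R,2R)-2-methyl-2-(nitromethyl)-4-oxocyclohexane-1-carboxylate
Conditions: 2 (10 equiv), cyclohexane-1,2-diamine-derived primary amine–thiourea (15 mol %, enantiomer chosen for the 2R adduct), PhCO2H (15 mol %), PhMe, 30 °C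
Reagents that add atoms: none
Why: Iminium-activated asymmetric Michael addition of a nitronate to a 3-methylcyclohexenone should set the quaternary carbon (C10) under catalyst control, reinforced by attack anti to the neighbouring ester, while the ester-bearing centre of 1 racemises through the dienamine so that both enantiomers of 1 converge on 3 (this centre is equilibrated again in step 5).

Step 2
Reactants: 4 3-methylbut-2-enal
Product: 5 3-methylbut-2-ene-1,1-diyl diacetate
Conditions: Ac2O (1.2 equiv), FeCl3 (1 mol %), neat, 0 °C to rt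
Reagents that add atoms: acetic anhydride, CC(=O)OC(C)=O
Why: Lewis-acid-catalysed acylal formation converts the aldehyde into a geminal diacetate, which is a substrate for π-allyl palladium chemistry.

Step 3
Reactants: 3 ethyl (1R,2R)-2-methyl-2-(nitromethyl)-4-oxocyclohexane-1-carboxylate, 5 3-methylbut-2-ene-1,1-diyl diacetate
Product: 8 ethyl (1R,4aR,8aR)-5,5,8a-trimethyl-8-nitro-4-oxo-1,2,3,4,4a,5,8,8a-octahydronaphthalene-1-carboxylate (epimers at the nitro carbon), via acetoxy nitro adduct 6 (not isolated), via nitrodiene 7 (not isolated)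
Conditions: Pd(PPh3)4 (5 mol %), DBU (2.5 equiv), THF, 0 °C, then 45 °C
Reagents that add atoms: none
Why: Proposed new method: zerovalent palladium should ionise one acetate of 5 to a 1-acetoxy-π-allyl complex that the nitronate of 3 (C1) attacks at the acetoxy-bearing carbon (C2) to give 6; E1cB loss of acetic acid then gives nitrodiene 7, and the C5 enolate of the C6 ketone adds to the dimethyl-substituted terminus (C4) in a vinylogous Michael reaction (a second ionisation of 6 and enolate attack on the π-allyl complex would form the same bond). The closest known reactions are the Tsuji–Trost allylation of nitroalkanes, the use of allylic geminal diacetates as 1,1-bis-electrophiles, nitroalkene formation from β-acetoxy nitro compounds and intramolecular nitro-Michael cyclisation; their union in a [3+3] annulation is new. Ring A closes in a 6-endo-trig mode, because attack at C2 would require a four-membered ring. The new C5 centre is α to the C6 ketone and should equilibrate under DBU to the trans ring fusion (H5 anti to the C10 methyl); the nitro-bearing C1 centre forms unselectively and is removed in step 4. The step needs C-allylation at the less hindered allyl terminus, which the bulk of the CMe2 end should secure, and it needs the C5 ketone enolate, not the C9 ester enolate, to close the ring, which the higher acidity and lower hindrance of the ketone α-methylene should secure.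

Step 4
Reactants: 8 ethyl (1R,4aR,8aR)-5,5,8a-trimethyl-8-nitro-4-oxo-1,2,3,4,4a,5,8,8a-octahydronaphthalene-1-carboxylate
Product: 9 ethyl (1R,4aR,8aR)-5,5,8a-trimethyl-4-oxo-1,2,3,4,4a,5,8,8a-octahydronaphthalene-1-carboxylate (any C1=C2 alkene isomer is carried along)
Conditions: Pd(PPh3)4 (5 mol %), HCO2NH4 (3 equiv), THF, 60 °C
Reagents that add atoms: none
Why: Allylic nitro compounds ionise with zerovalent palladium to π-allyl complexes that formate reduces (Tsuji–Trost-type hydrogenolysis); this π-allyl unit has no β-hydrogen, and both alkene regioisomers converge in step 5.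

Step 5
Reactants: 9 ethyl (1R,4aR,8aR)-5,5,8a-trimethyl-4-oxo-1,2,3,4,4a,5,8,8a-octahydronaphthalene-1-carboxylate
Product: 10 ethyl (1R,4aR,8aR)-5,5,8a-trimethyl-4-oxodecahydronaphthalene-1-carboxylate
Conditions: H2 (1 atm), 10% Pd/C, EtOAc, rt; then NaOEt (0.2 equiv), EtOH, rt
Reagents that add atoms: none
Why: Heterogeneous hydrogenation saturates the disubstituted ring A alkene, and alkoxide equilibration of the two epimerisable centres (C5 α to the ketone, C9 α to the ester) should deliver the trans-decalone with the equatorial ester.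

Step 6
Reactants: 10 ethyl (1R,4aR,8aR)-5,5,8a-trimethyl-4-oxodecahydronaphthalene-1-carboxylate
Product: 11 ethyl (1R,4aR,8aR)-5,5,8a-trimethyl-4-oxo-1,4,4a,5,6,7,8,8a-octahydronaphthalene-1-carboxylate
Conditions: IBX (2.5 equiv), DMSO/PhMe, 70 °C
Reagents that add atoms: none
Why: IBX dehydrogenation of a ketone to its enone can only run towards C7–C8 here, because on the C5 side both neighbours (C4 and C10) are quaternary and carry no hydrogen.

Step 7
Reactants: 11 ethyl (1R,4aR,8aR)-5,5,8a-trimethyl-4-oxo-1,4,4a,5,6,7,8,8a-octahydronaphthalene-1-carboxylate, 12 1,3-dioxolane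
Product: 13 ethyl (1R,2S,4aR,8aR)-2-(1,3-dioxolan-2-yl)-5,5,8a-trimethyl-4-oxodecahydronaphthalene-1-carboxylate
Conditions: 12 (solvent), Ph2CO (0.2 equiv), hν (350 nm), rt
Reagents that add atoms: none
Why: Triplet benzophenone abstracts the C2 hydrogen of 1,3-dioxolane and the nucleophilic dioxolanyl radical adds to the enone β-carbon C8 (Giese-type addition, a masked formylation); approach anti to the axial C10 methyl should place the acetal equatorial, and this centre is erased in step 16 in any case.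

Step 8
Reactants: 13 ethyl (1R,2S,4aR,8aR)-2-(1,3-dioxolan-2-yl)-5,5,8a-trimethyl-4-oxodecahydronaphthalene-1-carboxylate
Product: 14 ethyl (1R,2S,4aR,8aR)-2-(1,3-dioxolan-2-yl)-5,5,8a-trimethyl-4-(trifluoromethylsulfonyloxy)-1,2,4a,5,6,7,8,8a-octahydronaphthalene-1-carboxylate
Conditions: KN(SiMe3)2 (1.05 equiv), THF, −78 °C; then PhNTf2
Reagents that add atoms: N-phenyl-bis(trifluoromethanesulfonimide), O=S(=O)(N(c1ccccc1)S(=O)(=O)C(F)(F)F)C(F)(F)F
Why: Kinetic deprotonation should occur at the C7 methylene, not at the hindered C5 methine, and O-triflation of that enolate fixes the C6=C7 enol triflate.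

Step 9
Reactants: 14 ethyl (1R,2S,4aR,8aR)-2-(1,3-dioxolan-2-yl)-5,5,8a-trimethyl-4-(trifluoromethylsulfonyloxy)-1,2,4a,5,6,7,8,8a-octahydronaphthalene-1-carboxylate
Product: 15 ethyl (1R,2S,4aR,8aR)-2-(1,3-dioxolan-2-yl)-5,5,8a-trimethyl-1,2,4a,5,6,7,8,8a-octahydronaphthalene-1-carboxylate
Conditions: Pd(OAc)2 (5 mol %), PPh3 (10 mol %), Bu3N (3 equiv), HCO2H (2 equiv), DMF, 60 °C
Reagents that add atoms: none
Why: Palladium-catalysed formate reduction of an enol triflate replaces the triflate by hydrogen and leaves the C6=C7 alkene in place.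

Step 10
Reactants: 15 ethyl (1R,2S,4aR,8aR)-2-(1,3-dioxolan-2-yl)-5,5,8a-trimethyl-1,2,4a,5,6,7,8,8a-octahydronaphthalene-1-carboxylate
Product: 16 (1R,2S,4aR,8aR)-2-(1,3-dioxolan-2-yl)-5,5,8a-trimethyl-1,2,4a,5,6,7,8,8a-octahydronaphthalene-1-carbaldehyde
Conditions: i-Bu2AlH (1.1 equiv), CH2Cl2, −78 °C
Reagents that add atoms: none
Why: Low-temperature hydride reduction of a hindered ester should stop at the tetrahedral aluminate and give the aldehyde on work-up; the equatorial configuration at C9 is the thermodynamic one.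

Step 11
Reactants: 16 (1R,2S,4aR,8aR)-2-(1,3-dioxolan-2-yl)-5,5,8a-trimethyl-1,2,4a,5,6,7,8,8a-octahydronaphthalene-1-carbaldehyde
Product: 17 2-[(1R,2S,4aR,8aS)-1-ethenyl-5,5,8a-trimethyl-1,2,4a,5,6,7,8,8a-octahydronaphthalen-2-yl]-1,3-dioxolane
Conditions: Ph3PCH3Br, KOt-Bu, THF, 0 °C
Reagents that add atoms: methyltriphenylphosphonium bromide, C[P+](c1ccccc1)(c1ccccc1)c1ccccc1.[Br-]
Why: Wittig methylenation converts the C11 aldehyde into the C11=C12 vinyl group; the alkene is not conjugated to the aldehyde, so no double-bond migration is expected.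

Step 12
Reactants: 18 methyl 4-hydroxybut-2-ynoate
Product: 19 methyl (2Z)-4-hydroxy-3-iodobut-2-enoate
Conditions: NaI (2 equiv), AcOH, 70 °C
Reagents that add atoms: sodium iodide, [Na+].[I-]
Why: Conjugate addition of iodide to the ynoate followed by trans protonation (anti-hydroiodination) should give the Z β-iodo enoate, in which iodine is cis to the ester and the hydroxymethyl group cannot lactonise.

Step 13
Reactants: 17 2-[(1R,2S,4aR,8aS)-1-ethenyl-5,5,8a-trimethyl-1,2,4a,5,6,7,8,8a-octahydronaphthalen-2-yl]-1,3-dioxolane, 19 methyl (2Z)-4-hydroxy-3-iodobut-2-enoate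
Product: 21 methyl (2E)-3-{2-[(1R,2S,4aR,8aS)-2-(1,3-dioxolan-2-yl)-5,5,8a-trimethyl-1,2,4a,5,6,7,8,8a-octahydronaphthalen-1-yl]ethyl}-4-hydroxybut-2-enoate, via B-alkyl-9-BBN adduct 20 (not isolated)
Conditions: 9-BBN (1.5 equiv), THF, 0 °C to rt; then 19, PdCl2(dppf) (5 mol %), AsPh3 (10 mol %), Cs2CO3 (3 equiv), DMF/H2O, rt
Reagents that add atoms: none
Why: Hydroboration with 9-BBN is selective for the monosubstituted vinyl group over the hindered ring alkene, and the B-alkyl Suzuki–Miyaura coupling proceeds with retention at the vinyl iodide, so the new chain ends cis to the ester (2E).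

Step 14
Reactants: 21 methyl (2E)-3-{2-[(1R,2S,4aR,8aS)-2-(1,3-dioxolan-2-yl)-5,5,8a-trimethyl-1,2,4a,5,6,7,8,8a-octahydronaphthalen-1-yl]ethyl}-4-hydroxybut-2-enoate
Product: 22 methyl (2E)-3-{2-[(1R,2S,4aR,8aS)-2-formyl-5,5,8a-trimethyl-1,2,4a,5,6,7,8,8a-octahydronaphthalen-1-yl]ethyl}-4-hydroxybut-2-enoate
Conditions: 1 M HCl, THF, rt (short contact, buffered work-up)
Reagents that add atoms: water, O
Why: Acid hydrolysis of the dioxolane frees the C17 aldehyde; mild, brief conditions are chosen so that the β,γ-unsaturated aldehyde does not move into conjugation.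

Step 15
Reactants: 22 methyl (2E)-3-{2-[(1R,2S,4aR,8aS)-2-formyl-5,5,8a-trimethyl-1,2,4a,5,6,7,8,8a-octahydronaphthalen-1-yl]ethyl}-4-hydroxybut-2-enoate
Product: 23 methyl (2E)-3-{2-[(1R,2S,4aR,8aS)-2-formyl-5,5,8a-trimethyl-1,2,4a,5,6,7,8,8a-octahydronaphthalen-1-yl]ethyl}-4-(formyloxy)but-2-enoate
Conditions: acetic formic anhydride (preformed, 1.5 equiv), pyridine, CH2Cl2, 0 °C
Reagents that add atoms: acetic formic anhydride, CC(=O)OC=O
Why: The mixed anhydride transfers its formyl group to the only hydroxyl present (the primary C16 alcohol), so no selectivity between alcohols is needed.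

Step 16
Reactants: 23 methyl (2E)-3-{2-[(1R,2S,4aR,8aS)-2-formyl-5,5,8a-trimethyl-1,2,4a,5,6,7,8,8a-octahydronaphthalen-1-yl]ethyl}-4-(formyloxy)but-2-enoate
Product: 25 methyl (2E)-3-{2-[(1S,4R,4aR,8aS)-2-formyl-4-hydroxy-5,5,8a-trimethyl-1,4,4a,5,6,7,8,8a-octahydronaphthalen-1-yl]ethyl}-4-(formyloxy)but-2-enoate, via epoxy aldehyde 24 (not isolated)
Conditions: dimethyldioxirane (1.2 equiv), acetone, −20 °C; then Et3N (2 equiv), 0 °C
Reagents that add atoms: dimethyldioxirane, CC1(C)OO1
Why: The dioxirane should epoxidise the C6=C7 alkene (the side-chain enoate is electron-poor) from the face opposite the axial C10 and C4 methyls, and triethylamine then triggers E1cB opening of the β,γ-epoxy aldehyde, which moves the double bond to C7=C8 and leaves the C6 oxygen where the epoxide placed it (6R).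

**Compound list**

1 | ethyl 2-methyl-4-oxocyclohex-2-ene-1-carboxylate (racemic) | CCOC(=O)C1CCC(=O)C=C1C | starting material
2 | nitromethane | C[N+](=O)[O-] | starting material
3 | ethyl (1R,2R)-2-methyl-2-(nitromethyl)-4-oxocyclohexane-1-carboxylate | CCOC(=O)[C@@H]1CCC(=O)C[C@@]1(C)C[N+](=O)[O-] | intermediate
4 | 3-methylbut-2-enal | CC(C)=CC=O | starting material
5 | 3-methylbut-2-ene-1,1-diyl diacetate | CC(C)=CC(OC(C)=O)OC(C)=O | intermediate
6 | ethyl (1R,2R)-2-(2-acetoxy-4-methyl-1-nitropent-3-en-1-yl)-2-methyl-4-oxocyclohexane-1-carboxylate (side-chain epimers) | CCOC(=O)[C@@H]1CCC(=O)C[C@@]1(C)C([N+](=O)[O-])C(OC(C)=O)C=C(C)C | intermediate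
7 | ethyl (1R,2R)-2-methyl-2-[(1E)-4-methyl-1-nitropenta-1,3-dien-1-yl]-4-oxocyclohexane-1-carboxylate | CCOC(=O)[C@@H]1CCC(=O)C[C@@]1(C)/C([N+](=O)[O-])=C\C=C(C)C | intermediate
8 | ethyl (1R,4aR,8aR)-5,5,8a-trimethyl-8-nitro-4-oxo-1,2,3,4,4a,5,8,8a-octahydronaphthalene-1-carboxylate (C8 epimers) | CCOC(=O)[C@@H]1CCC(=O)[C@@H]2C(C)(C)C=CC([N+](=O)[O-])[C@@]12C | intermediate
9 | ethyl (1R,4aR,8aR)-5,5,8a-trimethyl-4-oxo-1,2,3,4,4a,5,8,8a-octahydronaphthalene-1-carboxylate | CCOC(=O)[C@@H]1CCC(=O)[C@@H]2C(C)(C)C=CC[C@@]12C | intermediate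
10 | ethyl (1R,4aR,8aR)-5,5,8a-trimethyl-4-oxodecahydronaphthalene-1-carboxylate | CCOC(=O)[C@@H]1CCC(=O)[C@@H]2C(C)(C)CCC[C@@]12C | intermediate
11 | ethyl (1R,4aR,8aR)-5,5,8a-trimethyl-4-oxo-1,4,4a,5,6,7,8,8a-octahydronaphthalene-1-carboxylate | CCOC(=O)[C@@H]1C=CC(=O)[C@@H]2C(C)(C)CCC[C@@]12C | intermediate
12 | 1,3-dioxolane | C1COCO1 | starting material
13 | ethyl (1R,2S,4aR,8aR)-2-(1,3-dioxolan-2-yl)-5,5,8a-trimethyl-4-oxodecahydronaphthalene-1-carboxylate | CCOC(=O)[C@@H]1[C@@H](C3OCCO3)CC(=O)[C@@H]2C(C)(C)CCC[C@@]12C | intermediate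
14 | ethyl (1R,2S,4aR,8aR)-2-(1,3-dioxolan-2-yl)-5,5,8a-trimethyl-4-(trifluoromethylsulfonyloxy)-1,2,4a,5,6,7,8,8a-octahydronaphthalene-1-carboxylate | CCOC(=O)[C@@H]1[C@@H](C3OCCO3)C=C(OS(=O)(=O)C(F)(F)F)[C@@H]2C(C)(C)CCC[C@@]12C | intermediate
15 | ethyl (1R,2S,4aR,8aR)-2-(1,3-dioxolan-2-yl)-5,5,8a-trimethyl-1,2,4a,5,6,7,8,8a-octahydronaphthalene-1-carboxylate | CCOC(=O)[C@@H]1[C@@H](C3OCCO3)C=C[C@@H]2C(C)(C)CCC[C@@]12C | intermediate
16 | (1R,2S,4aR,8aR)-2-(1,3-dioxolan-2-yl)-5,5,8a-trimethyl-1,2,4a,5,6,7,8,8a-octahydronaphthalene-1-carbaldehyde | O=C[C@@H]1[C@@H](C3OCCO3)C=C[C@@H]2C(C)(C)CCC[C@@]12C | intermediate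
17 | 2-[(1R,2S,4aR,8aS)-1-ethenyl-5,5,8a-trimethyl-1,2,4a,5,6,7,8,8a-octahydronaphthalen-2-yl]-1,3-dioxolane | C=C[C@@H]1[C@@H](C3OCCO3)C=C[C@@H]2C(C)(C)CCC[C@@]12C | intermediate
18 | methyl 4-hydroxybut-2-ynoate | COC(=O)C#CCO | starting material
19 | methyl (2Z)-4-hydroxy-3-iodobut-2-enoate | COC(=O)/C=C(\I)CO | intermediate
20 | B-alkyl-9-BBN adduct of 17 (boron on C12) | C(C[C@@H]1[C@@H](C3OCCO3)C=C[C@@H]2C(C)(C)CCC[C@@]12C)B1C2CCCC1CCC2 | intermediate
21 | methyl (2E)-3-{2-[(1R,2S,4aR,8aS)-2-(1,3-dioxolan-2-yl)-5,5,8a-trimethyl-1,2,4a,5,6,7,8,8a-octahydronaphthalen-1-yl]ethyl}-4-hydroxybut-2-enoate | COC(=O)/C=C(\CC[C@@H]1[C@@H](C3OCCO3)C=C[C@@H]2C(C)(C)CCC[C@@]12C)CO | intermediate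
22 | methyl (2E)-3-{2-[(1R,2S,4aR,8aS)-2-formyl-5,5,8a-trimethyl-1,2,4a,5,6,7,8,8a-octahydronaphthalen-1-yl]ethyl}-4-hydroxybut-2-enoate | COC(=O)/C=C(\CC[C@@H]1[C@@H](C=O)C=C[C@@H]2C(C)(C)CCC[C@@]12C)CO | intermediate
23 | methyl (2E)-3-{2-[(1R,2S,4aR,8aS)-2-formyl-5,5,8a-trimethyl-1,2,4a,5,6,7,8,8a-octahydronaphthalen-1-yl]ethyl}-4-(formyloxy)but-2-enoate | COC(=O)/C=C(\CC[C@@H]1[C@@H](C=O)C=C[C@@H]2C(C)(C)CCC[C@@]12C)COC=O | intermediate
24 | 6,7-epoxide of 23 (oxygen on the face opposite the C10 methyl) | COC(=O)/C=C(\CC[C@@H]1[C@@H](C=O)[C@H]3O[C@H]3[C@@H]2C(C)(C)CCC[C@@]12C)COC=O | intermediate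
25 | methyl (2E)-3-{2-[(1S,4R,4aR,8aS)-2-formyl-4-hydroxy-5,5,8a-trimethyl-1,4,4a,5,6,7,8,8a-octahydronaphthalen-1-yl]ethyl}-4-(formyloxy)but-2-enoate | COC(=O)/C=C(\CC[C@@H]1C(C=O)=C[C@@H](O)[C@@H]2C(C)(C)CCC[C@@]12C)COC=O | target

**Totals and risks**

Total step count: 16. Longest linear sequence: 14 steps (steps 1, 3 to 11 and 13 to 16).

Steps most likely to fail:

1. Step 3 (Proposed new method). The ring-closing vinylogous Michael addition forms a hindered bond between a quaternary and a tertiary carbon and may stall at nitrodiene 7. Intermolecular 1,4-addition of a nitronate to 7 may also compete, as may early ionisation of the allylic nitro group. The fallback uses known reactions and sets out from 3. Tsuji–Trost allylation of its nitronate with methyl 3-methylbut-2-en-1-yl carbonate (Pd(PPh3)4, THF) should give ethyl (1R,2R)-2-methyl-2-(4-methyl-1-nitropent-3-en-1-yl)-4-oxocyclohexane-1-carboxylate F1. SnCl4 in CH2Cl2 at −78 °C should then form the C4–C5 bond by attack of the ketone enol on the tertiary cation (cation–olefin cyclisation), giving ethyl (1R,4aR,8aR)-5,5,8a-trimethyl-8-nitro-4-oxodecahydronaphthalene-1-carboxylate F2. Radical denitration (Bu3SnH, AIBN, PhMe, reflux) followed by the NaOEt equilibration used in step 5 comes back to the route at 10.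

2. Step 1. Facial control at the hindered β-carbon may be insufficient, or the addition may be slow because 1 is partly held as its unreactive dienolate. The fallback replaces catalyst control by a covalent auxiliary and sets out from 1. Transesterification with (1R,2S,5R)-menthol (Ti(OEt)4 cat., PhMe, reflux) gives (1R,2S,5R)-menthyl 2-methyl-4-oxocyclohex-2-ene-1-carboxylate F3. DBU-mediated addition of nitromethane then gives two separable diastereomers, the wanted menthyl (1R,2R)-2-methyl-2-(nitromethyl)-4-oxocyclohexane-1-carboxylate F4 and its (1S,2S) isomer F5. After crystallisation or chromatography, Ti(OEt)4 in EtOH converts F4 into 3, where the route is rejoined.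

3. Step 16. The dioxirane may oxidise the aldehyde, epoxidation may be unselective between the two faces, or the β,γ-unsaturated aldehyde may slip into conjugation before it is epoxidised. The fallback sets out from 23 and makes that migration deliberate. DBU isomerises 23 to the conjugated enal methyl (2E)-3-{2-[(1S,4aR,8aR)-2-formyl-5,5,8a-trimethyl-1,4,4a,5,6,7,8,8a-octahydronaphthalen-1-yl]ethyl}-4-(formyloxy)but-2-enoate F6. Allylic hydroxylation at C6 with SeO2 (cat.) and t-BuOOH, on the face away from the axial methyls, then comes back to the route at 25.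

Further compounds
F1 | step 3 | ethyl (1R,2R)-2-methyl-2-(4-methyl-1-nitropent-3-en-1-yl)-4-oxocyclohexane-1-carboxylate (side-chain epimers) | CCOC(=O)[C@@H]1CCC(=O)C[C@@]1(C)C([N+](=O)[O-])CC=C(C)C
F2 | step 3 | ethyl (1R,4aR,8aR)-5,5,8a-trimethyl-8-nitro-4-oxodecahydronaphthalene-1-carboxylate (C8 epimers) | CCOC(=O)[C@@H]1CCC(=O)[C@@H]2C(C)(C)CCC([N+](=O)[O-])[C@@]12C
F3 | step 1 | (1R,2S,5R)-menthyl 2-methyl-4-oxocyclohex-2-ene-1-carboxylate (epimers at the ester-bearing ring carbon) | CC(C)[C@@H]1CC[C@@H](C)C[C@H]1OC(=O)C1CCC(=O)C=C1C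
F4 | step 1 | (1R,2S,5R)-menthyl (1R,2R)-2-methyl-2-(nitromethyl)-4-oxocyclohexane-1-carboxylate | CC(C)[C@@H]1CC[C@@H](C)C[C@H]1OC(=O)[C@@H]1CCC(=O)C[C@@]1(C)C[N+](=O)[O-]
F5 | step 1 | (1R,2S,5R)-menthyl (1S,2S)-2-methyl-2-(nitromethyl)-4-oxocyclohexane-1-carboxylate | CC(C)[C@@H]1CC[C@@H](C)C[C@H]1OC(=O)[C@H]1CCC(=O)C[C@]1(C)C[N+](=O)[O-]
F6 | step 16 | methyl (2E)-3-{2-[(1S,4aR,8aR)-2-formyl-5,5,8a-trimethyl-1,4,4a,5,6,7,8,8a-octahydronaphthalen-1-yl]ethyl}-4-(formyloxy)but-2-enoate | COC(=O)/C=C(\CC[C@@H]1C(C=O)=CC[C@@H]2C(C)(C)CCC[C@@]12C)COC=O
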